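TBS = tert-butyldimethylsilyl throughout.

## Analysis of the target

Integric acid is an eremophilane-type sesquiterpenoid and is numbered here as one. Ring A is C1, C2, C3, C4, C5, C10 and ring B is C5 to C10. C14 is the methyl on C5, C15 the carboxyl carbon on C4, and C11 (with methylene C12 and formyl C13) the propenal unit on C7. Ring B carries the C8 ketone conjugated with C9=C10, C7 carries the 2-substituted acrolein, and C1 carries the (2E,4S)-2,4-dimethyloct-2-enoate. The ring stereocentres are 1R, 4S, 5R, 7S. C14, C15 and the C1 oxygen lie on one face (C15 equatorial, C1–O axial and 1,3-diaxial to C14), and the C7 substituent lies on the other, equatorial and therefore in the thermodynamic position next to the ketone. The sensitive groups are the enal (a Michael acceptor whose exocyclic double bond can migrate into conjugation through the acidic C7–H), the γ-acyloxy enone (elimination) and the free acid. The hard part is the quaternary C5 between the C4 stereocentre and the trigonal C10, together with oxidised carbons spread over both rings (C1, C8, C13, C15). The strategy rests on one feature: C5–C10 and C6–C7 lie 1,4 to each other across ring B with the C8 oxygen between C7 and C9. A C7=C8(O)–C9=C10 diene joined through C1–C4 to a C5=C6 dienophile therefore closes both rings at once.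

## Retrosynthetic reasoning

**38 to 35.** The enal is the most fragile group and is made last. Removing the C12 methylene gives aldehyde 37 (an aldehyde α-methylenation forward). Aldehyde 37 comes from the terminal alkene of the 7-allyl compound 35 by oxidative cleavage. An allyl group is used because an enolate can be allylated reliably but not vinylated; losing one carbon and adding one turns allyl into the propenal unit with the right connectivity.

**35 to 21 and 30.** The C15 carboxyl is taken back to the silyl-protected primary alcohol of 32 (via 33). The acid is released only after the ester is in place and is carried unprotected through the last two steps. The C1–O acyl bond is cut to the axial alcohol 21 and acid 30, so the side chain arrives as one enantiopure piece.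

**30 to 2 and 22.** The C2'=C3' bond of 30 is a Wittig disconnection to ylide 27 and aldehyde 28, made from alcohol 26. Its single stereocentre comes from auxiliary-controlled methylation of imide 23, built from 2 and 22.

**21 to 19.** The C1–O bond is cut. Forward, enone 19 is extended to the dienol silyl ether 20 and oxidised at its terminus C1. Axial attack syn to C14 gives the required 1R configuration, so no tether oxygen has to be carried through the cycloaddition.

**19 to 17.** The C7–C11 bond and the C6–H bond are cut together. Conjugate hydride addition to the less substituted double bond of the cross-conjugated dienone 17 gives a regiodefined C7 enolate, which is allylated anti to C14.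

**17 to 15.** Both ring B double bonds are taken back to the functions that the cycloaddition leaves behind. The C8 silyl enol ether of 15 gives C9=C10 by dehydrogenation, and the C6 sulfonyl group leaves as sulfinate to give C6=C7. The C6 and C10 centres of 15 disappear here.

**15 to 14.** This is the key disconnection: C5–C10 and C6–C7 are cut, opening rings A and B to the acyclic triene 14. Nowhere else can two ring bonds be cut so that the quaternary centre forms next to an existing stereocentre (C4) in an intramolecular, chair-organised step.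

**14 to 11 and 12.** The diene is the enol silyl ether of methyl enone 13. The C9=C10 bond of 13 is a cross-metathesis disconnection to the terminal alkene 11 and enone 12. The enone is introduced late so that it never meets strong bases or nucleophiles.

**11 to 9 and 10.** The C5=C6 bond is a Horner–Wadsworth–Emmons disconnection to methyl ketone 9 and phosphonate 10.

**9 to 1 and 2.** The C5–C14 bond comes from a Weinreb amide (8, from 7). The C4–C15 bond comes from auxiliary-controlled hydroxymethylation of imide 4, made from acid 1 and auxiliary 2. The C4 stereocentre is thus the only one installed by a reagent in the main chain; C5, C7 and C1 are relayed from it.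

## Alternatives that were turned down

**Alternative 1:** ring B is cut at C5–C6 and C7–C8. Forward, the ring A 1-ethoxydiene A2 (C5=C10 in the ring, C9=C8–OEt outside it) adds to 12 under heat or pressure to give octalin A1.
- For: it is convergent and the polarity of diene and dienophile is matched, so the regiochemistry is reliable. The C1 oxygen, C15 at the carboxyl level and two of the three side-chain carbons are in place after the key step. On these points it is stronger than the chosen route, which adds the C1 oxygen and C11–C13 after ring formation.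
- Against: the quaternary C5 must form intermolecularly at a tetrasubstituted, ring-bound diene terminus. The reactive s-cis conformer of A2 is strained against the C1 silyloxy group. The C5 face is flanked by the C4 and C1 substituents, which need not cooperate. A2 needs a stereodefined ring A before the key step. C8 arrives as an allylic ethyl ether that must be dealkylated and oxidised beside an enolisable acetyl group.
- Comparison: the chosen strategy forms the quaternary centre intramolecularly, relays it from one adjacent auxiliary-derived centre, and brings C8 in as the enol ether of the ketone itself.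

**Alternative 2:** C9=C10 and C1=C2 are cut. Forward, the second-generation Grubbs catalyst (H2IMes)(PCy3)Cl2Ru=CHPh starts at the C9 vinyl group of dienyne A4, closes ring B onto C10 of the siloxyalkyne and closes ring A from the resulting C1 siloxycarbene onto the prenyl olefin, giving A3.
- For: it is catalytic and mild, forms both rings in one operation, creates no stereocentre (so no diastereoselectivity question) and delivers C1 already oxidised. On mildness and on the C1 oxygen it is stronger than the chosen route.
- Against: the C4/C5 pair, a tertiary centre beside a quaternary propargylic one, must be built in the open chain A4, where no ring helps; this is the hard problem of the target and the key step does not address it. A3 has no oxygen at C8 and no handle at C7, so an allylic oxidation that must discriminate C8 from the ring A positions and a separate C7 functionalisation follow. The C1 ketone must later be reduced to the axial alcohol. The second closure needs a heteroatom-stabilised carbene to engage a trisubstituted olefin beside a quaternary centre.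
- Comparison: the chosen strategy makes C5 during ring formation under control of C4 and places the C8 oxygen and the C6=C7 handle directly.

**Alternative 3:** C4–C5 is cut. Forward, anodic or hypervalent-iodine oxidation of phenol A6 gives a phenoxonium ion that the tethered (E)-allylsilane attacks at the methyl-bearing para carbon C5 through C4, giving dienone A5.
- For: A5 is at the same cross-conjugated dienone stage as 17 but already carries the C1 oxygen and a vinyl group as C15 precursor, and it comes from a simple arene in few steps. On step count to the dienone it is stronger than the chosen route.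
- Against: two stereocentres (C4, C5) are set at once under control of the benzylic C1 centre only, through a chair whose preference for the silyloxy group is not secure. Solvent capture, ortho attack and oxidation or protodesilylation of the allylsilane compete. The vinyl group must later be cleaved to the acid in the presence of the dienone.
- Comparison: the chosen strategy sets C4 first with an auxiliary and C5 next to it by 1,2-relay, and reaches the same dienone type through the sulfone. It pays with a late C1 oxygenation.

Key step: step 9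

Remark on the chemistry: bicyclic intermediates are named as 11,12,13-trinoreremophilanes with the numbering defined above. The trans ring fusion drawn for 15 is the expected one and has no consequence, because C10 becomes trigonal in step 10.

## Route

Step 1
Reactants: 1 hept-6-enoic acid; 2 (S)-4-benzyloxazolidin-2-one
Product: 4 (S)-4-benzyl-3-(hept-6-enoyl)oxazolidin-2-one, via mixed pivalic anhydride 3 (not isolated)
Conditions: t-BuCOCl, Et3N, THF, −20 °C; then 2, LiCl, −20 °C to rt
Reagents that add atoms: none
Why: Mixed-anhydride N-acylation of an oxazolidinone; the auxiliary nitrogen attacks the unhindered heptenoyl carbonyl and no stereocentre is touched.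

Step 2
Reactants: 4 (S)-4-benzyl-3-(hept-6-enoyl)oxazolidin-2-one
Product: 6 (S)-4-benzyl-3-[(R)-2-(hydroxymethyl)hept-6-enoyl]oxazolidin-2-one, via chlorotitanium enolate 5 (not isolated)
Conditions: TiCl4, i-Pr2NEt, CH2Cl2, 0 °C; then 1,3,5-trioxane, TiCl4, 0 °C
Reagents that add atoms: 1,3,5-trioxane, C1OCOCO1
Why: Evans titanium-enolate hydroxymethylation; the chelated (Z)-enolate is attacked by TiCl4-activated formaldehyde on the face opposite the benzyl group, which sets C4 (R here, S in the later compounds after a change of substituent priorities).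

Step 3
Reactants: 6 (S)-4-benzyl-3-[(R)-2-(hydroxymethyl)hept-6-enoyl]oxazolidin-2-one
Product: 7 (R)-2-(hydroxymethyl)-N-methoxy-N-methylhept-6-enamide
Conditions: MeNHOMe·HCl, AlMe3, CH2Cl2, −15 °C to rt
Reagents that add atoms: N,O-dimethylhydroxylamine hydrochloride, CNOC.Cl
Why: Weinreb transamidation of an Evans imide; the free β-hydroxyl binds aluminium and directs the amide nucleophile to the exocyclic carbonyl, and C4 is not enolised; the auxiliary is recovered.

Step 4
Reactants: 7 (R)-2-(hydroxymethyl)-N-methoxy-N-methylhept-6-enamide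
Product: 8 (R)-2-[(tert-butyldimethylsilyloxy)methyl]-N-methoxy-N-methylhept-6-enamide
Conditions: TBSCl, imidazole, DMF, 0 °C to rt
Reagents that add atoms: tert-butyldimethylsilyl chloride, C[Si](C)(Cl)C(C)(C)C
Why: Standard silylation of a primary alcohol; the silyl ether is stable to every step up to step 20.

Step 5
Reactants: 8 (R)-2-[(tert-butyldimethylsilyloxy)methyl]-N-methoxy-N-methylhept-6-enamide
Product: 9 (R)-3-[(tert-butyldimethylsilyloxy)methyl]oct-7-en-2-one
Conditions: MeMgBr, THF, −78 to 0 °C; aq. NH4Cl
Reagents that add atoms: methylmagnesium bromide, C[Mg]Br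
Why: Weinreb ketone synthesis; the chelated tetrahedral intermediate holds until quench, so there is no over-addition and the α-centre C4 is not exposed to base as a ketone.

Step 6
Reactants: 9 (R)-3-[(tert-butyldimethylsilyloxy)methyl]oct-7-en-2-one; 10 diethyl (phenylsulfonylmethyl)phosphonate
Product: 11 (1E,3S)-3-[(tert-butyldimethylsilyloxy)methyl]-2-methyl-1-(phenylsulfonyl)octa-1,7-diene
Conditions: 10, n-BuLi, THF, −78 °C; then 9, −78 °C to rt
Reagents that add atoms: none
Why: Horner–Wadsworth–Emmons olefination of a methyl ketone; the sulfonyl group ends trans to the larger branched C4 substituent (E), and the stabilised, weakly basic anion used in slight deficit of base should leave C4–H alone. The geometry is not critical because C6 becomes trigonal again in step 10.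

Step 7
Reactants: 11 (1E,3S)-3-[(tert-butyldimethylsilyloxy)methyl]-2-methyl-1-(phenylsulfonyl)octa-1,7-diene; 12 but-3-en-2-one
Product: 13 (3E,8S,9E)-8-[(tert-butyldimethylsilyloxy)methyl]-9-methyl-10-(phenylsulfonyl)deca-3,9-dien-2-one
Conditions: 12 (3 equiv), second-generation Grubbs catalyst (H2IMes)(PCy3)Cl2Ru=CHPh (5 mol %), CH2Cl2, 40 °C
Reagents that add atoms: none
Why: Olefin cross-metathesis of a terminal alkene with an electron-poor enone gives the (E)-enone; the trisubstituted, electron-poor vinyl sulfone does not enter the catalytic cycle.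

Step 8
Reactants: 13 (3E,8S,9E)-8-[(tert-butyldimethylsilyloxy)methyl]-9-methyl-10-(phenylsulfonyl)deca-3,9-dien-2-one
Product: 14 (3E,8S,9E)-2-(tert-butyldimethylsilyloxy)-8-[(tert-butyldimethylsilyloxy)methyl]-9-methyl-10-(phenylsulfonyl)deca-1,3,9-triene
Conditions: TBSOTf, Et3N, CH2Cl2, −78 to 0 °C
Reagents that add atoms: tert-butyldimethylsilyl trifluoromethanesulfonate, C[Si](C)(OS(=O)(=O)C(F)(F)F)C(C)(C)C
Why: Soft enolisation of the methyl ketone gives the cross-conjugated 2-silyloxydiene from the methyl group; Et3N is too weak a base to deprotonate the vinyl sulfone at its α- or γ-positions.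

Step 9
Reactants: 14 (3E,8S,9E)-2-(tert-butyldimethylsilyloxy)-8-[(tert-butyldimethylsilyloxy)methyl]-9-methyl-10-(phenylsulfonyl)deca-1,3,9-triene
Product: 15 (4S,5S,6R,10S)-8,15-bis(tert-butyldimethylsilyloxy)-6-(phenylsulfonyl)-11,12,13-trinoreremophil-8-ene (trans-fused)
Conditions: PhMe (0.01 mol/L), 2,6-di-tert-butyl-4-methylphenol (cat.), propylene oxide (acid scavenger), silylated sealed tube, 170 °C
Reagents that add atoms: none
Why: Concerted but asynchronous thermal [4+2] cycloaddition: the 2-silyloxydiene C7=C8–C9=C10 (HOMO) adds suprafacially to the sulfonyl-activated C5=C6 (LUMO), forming C5–C10 and C6–C7 and leaving the C8=C9 silyl enol ether. The closest known reactions are intramolecular Diels–Alder reactions of 1,7,9-decatrienes that carry a silyloxy group on the diene or a sulfonyl group at the dienophile terminus; this case is slower because C5 becomes quaternary and because the tether forces the donor terminus C7 to bond to C6, the carbon next to sulfur, and not to the more electrophilic C5, hence 170 °C at high dilution. Ring A (C1, C2, C3, C4, C5, C10) closes through a chair-like arrangement of the four-carbon tether, an exo-type closure in which the dienophile double bond lies outside the new ring. Ring B (C5 to C10) is the boat-like cyclohexene ring of the cycloaddition itself. C5 is set relative to C4: in both chair transition states C6 must lie anti to C1, which makes C14 axial on ring A, and the C4 silyloxymethyl group prefers the equatorial site anti to the forming C5–C10 bond, so C14 ends cis to C15. C6 follows from the (E)-dienophile by suprafacial addition (sulfonyl cis to C14) and C10 from the orientation with the tether anti and the sulfonyl group endo (trans fusion); both become trigonal again in step 10, so a mixture at these two centres is harmless. The one selectivity that matters is therefore the dienophile face that C10 attacks at C5, secured by the single C4 stereocentre next to it; regiochemistry is fixed by the tether, the (E)-diene cannot undergo a 1,5-hydrogen shift, and acid-free glass protects the silyl enol ether.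

Step 10
Reactants: 15 (4S,5S,6R,10S)-8,15-bis(tert-butyldimethylsilyloxy)-6-(phenylsulfonyl)-11,12,13-trinoreremophil-8-ene
Product: 17 (4S,5R)-15-(tert-butyldimethylsilyloxy)-11,12,13-trinoreremophila-6,9-dien-8-one, via sulfonyl enone 16 (not isolated)
Conditions: Pd(OAc)2 (1.1 equiv), MeCN, rt to 40 °C; then DBU, rt
Reagents that add atoms: none
Why: Saegusa–Ito oxidation: palladation of the silyl enol ether at C9 and syn β-hydride elimination of H10 can only give the C9=C10 enone, with release of zerovalent palladium; DBU then removes H7 and expels benzenesulfinate (E1cB) to give C6=C7. The C6 and C10 centres are erased and the dienone cannot aromatise because C5 is quaternary.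

Step 11
Reactants: 17 (4S,5R)-15-(tert-butyldimethylsilyloxy)-11,12,13-trinoreremophila-6,9-dien-8-one
Product: 19 (4S,5R,7R)-7-allyl-15-(tert-butyldimethylsilyloxy)-11,12,13-trinoreremophil-9-en-8-one, via lithium enolate 18 (not isolated)
Conditions: LiBH(s-Bu)3, THF, −78 °C; then allyl bromide, −78 to 0 °C
Reagents that add atoms: allyl bromide, C=CCBr
Why: Conjugate hydride addition followed by enolate alkylation (reductive alkylation of an enone with a trialkylborohydride): hydride goes to the β-carbon C6, which bears only hydrogen, and not to the fully substituted C10. The regiodefined C7 enolate is allylated anti to the pseudo-axial C14, giving the equatorial allyl group, which is also the thermodynamic epimer.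

Step 12
Reactants: 19 (4S,5R,7R)-7-allyl-15-(tert-butyldimethylsilyloxy)-11,12,13-trinoreremophil-9-en-8-one
Product: 20 (4S,5R,7R)-7-allyl-8,15-bis(tert-butyldimethylsilyloxy)-11,12,13-trinoreremophila-1(10),8-diene
Conditions: TBSOTf, Et3N, CH2Cl2, 0 °C
Reagents that add atoms: tert-butyldimethylsilyl trifluoromethanesulfonate, C[Si](C)(OS(=O)(=O)C(F)(F)F)C(C)(C)C
Why: Soft enolisation of an octalenone gives the linearly conjugated dienol silyl ether by loss of a C1 proton, as with Δ4-3-keto steroids; the substituted, hindered C7 position is not the site of enolisation.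

Step 13
Reactants: 20 (4S,5R,7R)-7-allyl-8,15-bis(tert-butyldimethylsilyloxy)-11,12,13-trinoreremophila-1(10),8-diene
Product: 21 (1R,4S,5R,7R)-7-allyl-1-hydroxy-15-(tert-butyldimethylsilyloxy)-11,12,13-trinoreremophil-9-en-8-one
Conditions: mCPBA, NaHCO3, CH2Cl2, −20 to 0 °C
Reagents that add atoms: 3-chloroperoxybenzoic acid, OOC(=O)c1cccc(Cl)c1
Why: Vinylogous Rubottom oxidation: the peracid attacks the electron-rich diene terminus C1 far faster than the isolated allyl group, and opening of the C1–C10 epoxide with loss of silicon gives the γ-hydroxy enone. Attack is axial and syn to C14 for stereoelectronic reasons, as in the 6β-hydroxylation of steroidal 3,5-dienol ethers, which sets 1R.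

Step 14
Reactants: 2 (S)-4-benzyloxazolidin-2-one; 22 hexanoyl chloride
Product: 23 (S)-4-benzyl-3-hexanoyloxazolidin-2-one
Conditions: 22, Et3N, DMAP (cat.), CH2Cl2, 0 °C to rt
Reagents that add atoms: none
Why: DMAP-catalysed N-acylation of the oxazolidinone with an acid chloride.

Step 15
Reactants: 23 (S)-4-benzyl-3-hexanoyloxazolidin-2-one
Product: 25 (S)-4-benzyl-3-[(S)-2-methylhexanoyl]oxazolidin-2-one, via sodium enolate 24 (not isolated)
Conditions: NaN(SiMe3)2, THF, −78 °C; then MeI, −78 °C
Reagents that add atoms: iodomethane, CI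
Why: Evans alkylation; the chelated (Z)-sodium enolate is methylated on the face opposite the benzyl group, which sets the (S)-α-methyl centre of the side chain.

Step 16
Reactants: 25 (S)-4-benzyl-3-[(S)-2-methylhexanoyl]oxazolidin-2-one
Product: 26 (S)-2-methylhexan-1-ol
Conditions: LiBH4, Et2O, H2O (1 equiv), 0 °C
Reagents that add atoms: none
Why: Reductive removal of the auxiliary; hydride attacks the exocyclic carbonyl, the auxiliary is recovered and the α-centre is not epimerised.

Step 17
Reactants: 26 (S)-2-methylhexan-1-ol; 27 ethyl 2-(triphenylphosphoranylidene)propanoate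
Product: 29 ethyl (2E,4S)-2,4-dimethyloct-2-enoate, via (S)-2-methylhexanal 28 (not isolated)
Conditions: Dess–Martin periodinane, CH2Cl2, 0 °C to rt; then 27, rt
Reagents that add atoms: none
Why: Dess–Martin oxidation followed in the same flask by Wittig olefination with a stabilised α-methyl ylide, which gives the (E)-trisubstituted enoate; the volatile, epimerisable aldehyde is consumed as it forms.

Step 18
Reactants: 29 ethyl (2E,4S)-2,4-dimethyloct-2-enoate
Product: 30 (2E,4S)-2,4-dimethyloct-2-enoic acid
Conditions: LiOH, THF/MeOH/H2O, 40 °C; then aq. HCl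
Reagents that add atoms: lithium hydroxide, [Li+].[OH-]
Why: Saponification of an enoate; the γ-centre is not deprotonated by hydroxide and the (E)-geometry is the stable one.

Step 19
Reactants: 21 (1R,4S,5R,7R)-7-allyl-1-hydroxy-15-(tert-butyldimethylsilyloxy)-11,12,13-trinoreremophil-9-en-8-one; 30 (2E,4S)-2,4-dimethyloct-2-enoic acid
Product: 32 (1R,4S,5R,7R)-7-allyl-1-[(2E,4S)-2,4-dimethyloct-2-enoyloxy]-15-(tert-butyldimethylsilyloxy)-11,12,13-trinoreremophil-9-en-8-one, via mixed trichlorobenzoic anhydride 31 (not isolated)
Conditions: 30, 2,4,6-trichlorobenzoyl chloride, Et3N, THF, rt; then 21, DMAP, PhMe, rt to 40 °C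
Reagents that add atoms: none
Why: Yamaguchi esterification; DMAP transfers the enoyl group of the mixed anhydride to the hindered axial C1 alcohol with retention at C1, and neither C7 nor the side-chain centre is affected.

Step 20
Reactants: 32 (1R,4S,5R,7R)-7-allyl-1-[(2E,4S)-2,4-dimethyloct-2-enoyloxy]-15-(tert-butyldimethylsilyloxy)-11,12,13-trinoreremophil-9-en-8-one
Product: 33 (1R,4S,5R,7R)-7-allyl-1-[(2E,4S)-2,4-dimethyloct-2-enoyloxy]-15-hydroxy-11,12,13-trinoreremophil-9-en-8-one
Conditions: HF·pyridine, pyridine, THF, 0 °C to rt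
Reagents that add atoms: none
Why: Acidic fluoride cleaves the primary silyl ether without the basic conditions that could eliminate or migrate the C1 ester.

Step 21
Reactants: 33 (1R,4S,5R,7R)-7-allyl-1-[(2E,4S)-2,4-dimethyloct-2-enoyloxy]-15-hydroxy-11,12,13-trinoreremophil-9-en-8-one
Product: 35 (1R,4S,5R,7R)-7-allyl-1-[(2E,4S)-2,4-dimethyloct-2-enoyloxy]-8-oxo-11,12,13-trinoreremophil-9-en-15-oic acid, via C15 aldehyde 34 (not isolated)
Conditions: TEMPO (cat.), PhI(OAc)2, MeCN/H2O, rt
Reagents that add atoms: water, O
Why: Oxoammonium oxidation of the primary alcohol to the aldehyde and, through its hydrate, to the acid; alkenes, enone and ester are inert, and C4 keeps its equatorial, thermodynamically preferred configuration.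

Step 22
Reactants: 35 (1R,4S,5R,7R)-7-allyl-1-[(2E,4S)-2,4-dimethyloct-2-enoyloxy]-8-oxo-11,12,13-trinoreremophil-9-en-15-oic acid
Product: 37 (1R,4S,5R,7S)-1-[(2E,4S)-2,4-dimethyloct-2-enoyloxy]-8-oxo-7-(2-oxoethyl)-11,12,13-trinoreremophil-9-en-15-oic acid, via vicinal diol 36 (not isolated)
Conditions: OsO4 (cat.), NaIO4, 2,6-lutidine, dioxane/H2O, rt
Reagents that add atoms: osmium tetroxide, O=[Os](=O)(=O)=O (oxygen of the new aldehyde, regenerated by sodium periodate, [Na+].[O-]I(=O)(=O)=O)
Why: Lemieux–Johnson cleavage; OsO4 dihydroxylates the monosubstituted terminal alkene much faster than the electron-poor trisubstituted enone and enoate double bonds, and periodate cleaves the diol.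

Step 23
Reactants: 37 (1R,4S,5R,7S)-1-[(2E,4S)-2,4-dimethyloct-2-enoyloxy]-8-oxo-7-(2-oxoethyl)-11,12,13-trinoreremophil-9-en-15-oic acid
Product: 38 integric acid
Conditions: aq. CH2O (37 %), pyrrolidine (cat.), EtCO2H (cat.), i-PrOH, 45 °C
Reagents that add atoms: formaldehyde, C=O
Why: Amine-catalysed α-methylenation of an aldehyde (Mannich condensation through the enamine, then loss of the amine); only the aldehyde has an unhindered α-CH2 that forms an enamine readily, and C7 stays in its equatorial, thermodynamic configuration.

## Compound list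

1 | hept-6-enoic acid | C=CCCCCC(=O)O | starting material
2 | (S)-4-benzyloxazolidin-2-one | O=C1N[C@@H](Cc2ccccc2)CO1 | starting material
3 | hept-6-enoic pivalic anhydride | C=CCCCCC(=O)OC(=O)C(C)(C)C | intermediate (not isolated)
4 | (S)-4-benzyl-3-(hept-6-enoyl)oxazolidin-2-one | C=CCCCCC(=O)N1[C@@H](Cc2ccccc2)COC1=O | intermediate
5 | chlorotitanium (Z)-enolate of 4 | C=CCCC/C=C(\O[Ti](Cl)(Cl)Cl)N1[C@@H](Cc2ccccc2)COC1=O | intermediate (not isolated)
6 | (S)-4-benzyl-3-[(R)-2-(hydroxymethyl)hept-6-enoyl]oxazolidin-2-one | C=CCCC[C@H](CO)C(=O)N1[C@@H](Cc2ccccc2)COC1=O | intermediate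
7 | (R)-2-(hydroxymethyl)-N-methoxy-N-methylhept-6-enamide | C=CCCC[C@H](CO)C(=O)N(C)OC | intermediate
8 | (R)-2-[(tert-butyldimethylsilyloxy)methyl]-N-methoxy-N-methylhept-6-enamide | C=CCCC[C@H](CO[Si](C)(C)C(C)(C)C)C(=O)N(C)OC | intermediate
9 | (R)-3-[(tert-butyldimethylsilyloxy)methyl]oct-7-en-2-one | C=CCCC[C@H](CO[Si](C)(C)C(C)(C)C)C(C)=O | intermediate
10 | diethyl (phenylsulfonylmethyl)phosphonate | CCOP(=O)(CS(=O)(=O)c1ccccc1)OCC | starting material
11 | (1E,3S)-3-[(tert-butyldimethylsilyloxy)methyl]-2-methyl-1-(phenylsulfonyl)octa-1,7-diene | C=CCCC[C@H](CO[Si](C)(C)C(C)(C)C)/C(C)=C/S(=O)(=O)c1ccccc1 | intermediate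
12 | but-3-en-2-one | C=CC(C)=O | starting material
13 | (3E,8S,9E)-8-[(tert-butyldimethylsilyloxy)methyl]-9-methyl-10-(phenylsulfonyl)deca-3,9-dien-2-one | CC(=O)/C=C/CCC[C@H](CO[Si](C)(C)C(C)(C)C)/C(C)=C/S(=O)(=O)c1ccccc1 | intermediate
14 | (3E,8S,9E)-2-(tert-butyldimethylsilyloxy)-8-[(tert-butyldimethylsilyloxy)methyl]-9-methyl-10-(phenylsulfonyl)deca-1,3,9-triene | C=C(O[Si](C)(C)C(C)(C)C)/C=C/CCC[C@H](CO[Si](C)(C)C(C)(C)C)/C(C)=C/S(=O)(=O)c1ccccc1 | intermediate (key-step precursor)
15 | (4S,5S,6R,10S)-8,15-bis(tert-butyldimethylsilyloxy)-6-(phenylsulfonyl)-11,12,13-trinoreremophil-8-ene, trans-fused | C1[C@@H](S(=O)(=O)c3ccccc3)[C@@]2(C)[C@H](C=C1O[Si](C)(C)C(C)(C)C)CCC[C@@H]2CO[Si](C)(C)C(C)(C)C | intermediate (key-step product)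
16 | (4S,5R,6R)-15-(tert-butyldimethylsilyloxy)-6-(phenylsulfonyl)-11,12,13-trinoreremophil-9-en-8-one | O=C1C[C@@H](S(=O)(=O)c3ccccc3)[C@@]2(C)C(=C1)CCC[C@@H]2CO[Si](C)(C)C(C)(C)C | intermediate (not isolated)
17 | (4S,5R)-15-(tert-butyldimethylsilyloxy)-11,12,13-trinoreremophila-6,9-dien-8-one | O=C1C=C[C@@]2(C)C(=C1)CCC[C@@H]2CO[Si](C)(C)C(C)(C)C | intermediate
18 | lithium (4S,5R)-15-(tert-butyldimethylsilyloxy)-11,12,13-trinoreremophila-7,9-dien-8-olate | [Li+].[O-]C1=CC[C@@]2(C)C(=C1)CCC[C@@H]2CO[Si](C)(C)C(C)(C)C | intermediate (not isolated)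
19 | (4S,5R,7R)-7-allyl-15-(tert-butyldimethylsilyloxy)-11,12,13-trinoreremophil-9-en-8-one | C=CC[C@@H]1C[C@@]2(C)C(=CC1=O)CCC[C@@H]2CO[Si](C)(C)C(C)(C)C | intermediate
20 | (4S,5R,7R)-7-allyl-8,15-bis(tert-butyldimethylsilyloxy)-11,12,13-trinoreremophila-1(10),8-diene | C=CC[C@@H]1C[C@@]2(C)C(=CCC[C@@H]2CO[Si](C)(C)C(C)(C)C)C=C1O[Si](C)(C)C(C)(C)C | intermediate
21 | (1R,4S,5R,7R)-7-allyl-1-hydroxy-15-(tert-butyldimethylsilyloxy)-11,12,13-trinoreremophil-9-en-8-one | C=CC[C@@H]1C[C@@]2(C)C(=CC1=O)[C@H](O)CC[C@@H]2CO[Si](C)(C)C(C)(C)C | intermediate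
22 | hexanoyl chloride | CCCCCC(=O)Cl | starting material
23 | (S)-4-benzyl-3-hexanoyloxazolidin-2-one | CCCCCC(=O)N1[C@@H](Cc2ccccc2)COC1=O | intermediate
24 | sodium (Z)-enolate of 23 | [Na+].CCCC/C=C(\[O-])N1[C@@H](Cc2ccccc2)COC1=O | intermediate (not isolated)
25 | (S)-4-benzyl-3-[(S)-2-methylhexanoyl]oxazolidin-2-one | CCCC[C@H](C)C(=O)N1[C@@H](Cc2ccccc2)COC1=O | intermediate
26 | (S)-2-methylhexan-1-ol | CCCC[C@H](C)CO | intermediate
27 | ethyl 2-(triphenylphosphoranylidene)propanoate | CCOC(=O)C(C)=P(c1ccccc1)(c1ccccc1)c1ccccc1 | starting material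
28 | (S)-2-methylhexanal | CCCC[C@H](C)C=O | intermediate (not isolated)
29 | ethyl (2E,4S)-2,4-dimethyloct-2-enoate | CCCC[C@H](C)/C=C(\C)C(=O)OCC | intermediate
30 | (2E,4S)-2,4-dimethyloct-2-enoic acid | CCCC[C@H](C)/C=C(\C)C(=O)O | intermediate
31 | (2E,4S)-2,4-dimethyloct-2-enoic 2,4,6-trichlorobenzoic anhydride | CCCC[C@H](C)/C=C(\C)C(=O)OC(=O)c1c(Cl)cc(Cl)cc1Cl | intermediate (not isolated)
32 | (1R,4S,5R,7R)-7-allyl-1-[(2E,4S)-2,4-dimethyloct-2-enoyloxy]-15-(tert-butyldimethylsilyloxy)-11,12,13-trinoreremophil-9-en-8-one | C=CC[C@@H]1C[C@@]2(C)C(=CC1=O)[C@H](OC(=O)/C(C)=C/[C@@H](C)CCCC)CC[C@@H]2CO[Si](C)(C)C(C)(C)C | intermediate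
33 | (1R,4S,5R,7R)-7-allyl-1-[(2E,4S)-2,4-dimethyloct-2-enoyloxy]-15-hydroxy-11,12,13-trinoreremophil-9-en-8-one | C=CC[C@@H]1C[C@@]2(C)C(=CC1=O)[C@H](OC(=O)/C(C)=C/[C@@H](C)CCCC)CC[C@@H]2CO | intermediate
34 | (1R,4S,5R,7R)-7-allyl-1-[(2E,4S)-2,4-dimethyloct-2-enoyloxy]-8-oxo-11,12,13-trinoreremophil-9-en-15-al | C=CC[C@@H]1C[C@@]2(C)C(=CC1=O)[C@H](OC(=O)/C(C)=C/[C@@H](C)CCCC)CC[C@@H]2C=O | intermediate (not isolated)
35 | (1R,4S,5R,7R)-7-allyl-1-[(2E,4S)-2,4-dimethyloct-2-enoyloxy]-8-oxo-11,12,13-trinoreremophil-9-en-15-oic acid | C=CC[C@@H]1C[C@@]2(C)C(=CC1=O)[C@H](OC(=O)/C(C)=C/[C@@H](C)CCCC)CC[C@@H]2C(=O)O | intermediate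
36 | 7-(2,3-dihydroxypropyl) analogue of 35 (both carbinol epimers) | OCC(O)C[C@@H]1C[C@@]2(C)C(=CC1=O)[C@H](OC(=O)/C(C)=C/[C@@H](C)CCCC)CC[C@@H]2C(=O)O | intermediate (not isolated)
37 | (1R,4S,5R,7S)-1-[(2E,4S)-2,4-dimethyloct-2-enoyloxy]-8-oxo-7-(2-oxoethyl)-11,12,13-trinoreremophil-9-en-15-oic acid | O=CC[C@@H]1C[C@@]2(C)C(=CC1=O)[C@H](OC(=O)/C(C)=C/[C@@H](C)CCCC)CC[C@@H]2C(=O)O | intermediate
38 | integric acid | C=C(C=O)[C@@H]1C[C@@]2(C)C(=CC1=O)[C@H](OC(=O)/C(C)=C/[C@@H](C)CCCC)CC[C@@H]2C(=O)O | target

## Step count and least certain steps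

Total: 23 steps. Longest linear sequence: 18 steps (steps 1–13 and 19–23, from 1). Acid 30 is made in 5 steps (14–18) and joined in step 19.

**Step 9 (key step).** The cycloaddition may be too slow at temperatures the silyl dienol ether survives, so that desilylation or polymerisation of the diene overtakes it. The dienophile is trisubstituted, C5 becomes quaternary, and the tether forces the donor end of the diene onto the carbon next to sulfur instead of the electrophilic C5. The C4-to-C5 relay may also erode through boat-like or axial-C15 transition states.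

Fallback, from 9 back to 19, without the sulfone and with matched polarity: kinetic enolisation of 9 (LiN(i-Pr)2, THF, −78 °C) and trapping with PhNTf2 would give the terminal enol triflate F1. Palladium-catalysed reductive carbonylation (CO, Pd(PPh3)4, Bu3SnH, THF, 50 °C) would give the 2-substituted acrolein F2, in which the formyl carbon is C14 and the methylene is C6. Cross-metathesis with 12 as in step 7 gives enone F3, and TBSOTf/Et3N gives the silyloxydiene F4. In F4 the nucleophilic C7 meets the β-carbon C6 of a 1,1-disubstituted enal, so cycloaddition should occur at much lower temperature to the angular aldehyde F5, with the same chair control of C4/C5. The aldehyde is reduced to the methyl group through the tosylhydrazone F6 (TsNHNH2; then catecholborane, NaOAc), giving the silyl enol ether F7. Saegusa–Ito oxidation (Pd(OAc)2, MeCN) gives the enone F8, and LiN(i-Pr)2 then allyl bromide at −78 °C gives 19.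

**Step 6.** The olefination may give an E/Z mixture. The basic medium may epimerise C4 of the ketone before it reacts, or move the new double bond out of conjugation (vinyl to allyl sulfone), which would also scramble C4.

Fallback, from 8 back to 11, without a base at the ketone or vinyl sulfone stage: i-Bu2AlH reduction of 8 gives the aldehyde F9. Ohira–Bestmann homologation (dimethyl (1-diazo-2-oxopropyl)phosphonate, K2CO3, MeOH) gives the alkyne F10. Negishi carboalumination and iodination (AlMe3, Cp2ZrCl2 cat.; then I2) gives the (E)-alkenyl iodide F11 with defined geometry; the alkyne reacts far faster than the terminal alkene. Copper-catalysed coupling with PhSO2Na (CuI, L-proline sodium salt, DMSO, 90 °C) gives 11 with retention.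

**Step 11.** Hydride may add to the carbonyl (1,2-reduction) instead of the neopentyl C6. The boron-complexed enolate may alkylate slowly, so that proton transfer and double allylation compete.

Fallback, from 17 back to 19, with a catalytic metal hydride in place of the borohydride and a boron-free enolate: 1,4-hydrosilylation of 17 with Et3SiH and RhCl(PPh3)3 (cat., PhMe, 50 °C) puts hydrogen on C6 of the less substituted enone and silicon on oxygen. A monohydrosilane adds to enones in the conjugate sense, so the carbonyl is not reduced and the product is the triethylsilyl dienol ether F12, which can be isolated. MeLi in THF at 0 °C then cleaves the O–Si bond and releases the lithium enolate 18 free of trialkylborane, and allyl bromide at −78 to 0 °C gives 19.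

**Step 13.** Enolisation in step 12 may go toward C7 (cross-conjugated dienol ether). The peracid may then attack C9 instead of C1, attack C1 from the face anti to C14, or epoxidise the allyl group.

Fallback, from 19 back to 32, skipping 21 and step 19: deconjugation of 19 (KOt-Bu, t-BuOH; kinetic protonation of the dienolate at C9 with aq. AcOH) gives the β,γ-enone F13. Epoxidation with mCPBA occurs on the trisubstituted C1=C10 bond from the face anti to C14 and gives the epoxide F14. Et3N opens it by β-elimination to the equatorial alcohol F15, the C1 epimer of 21. Mitsunobu esterification with 30 (PPh3, diisopropyl azodicarboxylate, THF) installs the ester with inversion and gives 32.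

**Step 23.** The amine catalyst may add to the product enal. The exocyclic double bond may migrate into conjugation through the acidic C7–H. A free acid carrying an enal may be hard to purify.

Fallback, from 35 back to 38, with the acid masked and a stoichiometric Mannich route: tert-butyl 2,2,2-trichloroacetimidate with BF3·OEt2 (cat.) converts 35 into the tert-butyl ester F16. OsO4/NaIO4 as in step 22 gives the aldehyde F17. Dimethylmethyleneiminium iodide with Et3N in CH2Cl2, followed by elimination of the Mannich base on silica, gives the enal F18. CF3CO2H in CH2Cl2 at 0 °C releases 38.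

## Further compounds

F1 | step 9 | (R)-3-[(tert-butyldimethylsilyloxy)methyl]octa-1,7-dien-2-yl trifluoromethanesulfonate | C=C(OS(=O)(=O)C(F)(F)F)[C@@H](CO[Si](C)(C)C(C)(C)C)CCCC=C
F2 | step 9 | (S)-3-[(tert-butyldimethylsilyloxy)methyl]-2-methylideneoct-7-enal | C=C(C=O)[C@@H](CO[Si](C)(C)C(C)(C)C)CCCC=C
F3 | step 9 | (3S,7E)-3-[(tert-butyldimethylsilyloxy)methyl]-2-methylidene-9-oxodec-7-enal | C=C(C=O)[C@@H](CO[Si](C)(C)C(C)(C)C)CCC/C=C/C(C)=O
F4 | step 9 | (3S,7E)-9-(tert-butyldimethylsilyloxy)-3-[(tert-butyldimethylsilyloxy)methyl]-2-methylidenedeca-7,9-dienal | C=C(C=O)[C@@H](CO[Si](C)(C)C(C)(C)C)CCC/C=C/C(=C)O[Si](C)(C)C(C)(C)C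
F5 | step 9 | trans-fused 8,15-bis(tert-butyldimethylsilyloxy)-11,12,13-trinoreremophil-8-en-14-al (C14 cis to C15) | C1C[C@@]2(C=O)[C@H](C=C1O[Si](C)(C)C(C)(C)C)CCC[C@@H]2CO[Si](C)(C)C(C)(C)C
F6 | step 9 | tosylhydrazone of F5 | C1C[C@@]2(/C=N/NS(=O)(=O)c3ccc(C)cc3)[C@H](C=C1O[Si](C)(C)C(C)(C)C)CCC[C@@H]2CO[Si](C)(C)C(C)(C)C
F7 | step 9 | (4S,5S,10S)-8,15-bis(tert-butyldimethylsilyloxy)-11,12,13-trinoreremophil-8-ene | C1C[C@@]2(C)[C@H](C=C1O[Si](C)(C)C(C)(C)C)CCC[C@@H]2CO[Si](C)(C)C(C)(C)C
F8 | step 9 | (4S,5R)-15-(tert-butyldimethylsilyloxy)-11,12,13-trinoreremophil-9-en-8-one | O=C1CC[C@@]2(C)C(=C1)CCC[C@@H]2CO[Si](C)(C)C(C)(C)C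
F9 | step 6 | (R)-2-[(tert-butyldimethylsilyloxy)methyl]hept-6-enal | C=CCCC[C@H](CO[Si](C)(C)C(C)(C)C)C=O
F10 | step 6 | (S)-3-[(tert-butyldimethylsilyloxy)methyl]oct-7-en-1-yne | C=CCCC[C@H](CO[Si](C)(C)C(C)(C)C)C#C
F11 | step 6 | (1E,3S)-3-[(tert-butyldimethylsilyloxy)methyl]-1-iodo-2-methylocta-1,7-diene | C=CCCC[C@H](CO[Si](C)(C)C(C)(C)C)/C(C)=C/I
F12 | step 11 | (4S,5R)-15-(tert-butyldimethylsilyloxy)-8-(triethylsilyloxy)-11,12,13-trinoreremophila-7,9-diene | CC[Si](CC)(CC)OC1=CC[C@@]2(C)C(=C1)CCC[C@@H]2CO[Si](C)(C)C(C)(C)C
F13 | step 13 | (4S,5R,7R)-7-allyl-15-(tert-butyldimethylsilyloxy)-11,12,13-trinoreremophil-1(10)-en-8-one | C=CC[C@@H]1C[C@@]2(C)C(=CCC[C@@H]2CO[Si](C)(C)C(C)(C)C)CC1=O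
F14 | step 13 | 1,10-epoxide of F13, oxygen trans to C14 | C=CC[C@@H]1C[C@@]2(C)[C@@]3(CC1=O)O[C@H]3CC[C@@H]2CO[Si](C)(C)C(C)(C)C
F15 | step 13 | (1S,4S,5R,7R)-7-allyl-1-hydroxy-15-(tert-butyldimethylsilyloxy)-11,12,13-trinoreremophil-9-en-8-one (C1 epimer of 21) | C=CC[C@@H]1C[C@@]2(C)C(=CC1=O)[C@@H](O)CC[C@@H]2CO[Si](C)(C)C(C)(C)C
F16 | step 23 | tert-butyl ester of 35 | C=CC[C@@H]1C[C@@]2(C)C(=CC1=O)[C@H](OC(=O)/C(C)=C/[C@@H](C)CCCC)CC[C@@H]2C(=O)OC(C)(C)C
F17 | step 23 | tert-butyl ester of 37 | O=CC[C@@H]1C[C@@]2(C)C(=CC1=O)[C@H](OC(=O)/C(C)=C/[C@@H](C)CCCC)CC[C@@H]2C(=O)OC(C)(C)C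
F18 | step 23 | tert-butyl ester of integric acid | C=C(C=O)[C@@H]1C[C@@]2(C)C(=CC1=O)[C@H](OC(=O)/C(C)=C/[C@@H](C)CCCC)CC[C@@H]2C(=O)OC(C)(C)C
A1 | alternative 1 | 7-acetyl-8-ethoxy-5-methyl octalin ester (1-silyloxy, 2-(trimethylsilyl)ethyl ester at C15) | CC(=O)[C@@H]1C[C@@]2(C)C(=C[C@@H]1OCC)[C@H](O[Si](C)(C)C(C)(C)C)CC[C@@H]2C(=O)OCC[Si](C)(C)C
A2 | alternative 1 | ring A 1-ethoxydiene (C5=C10 in the ring, (E)-C9=C8–OEt side arm) | CCO/C=C/C1=C(C)[C@@H](C(=O)OCC[Si](C)(C)C)CC[C@H]1O[Si](C)(C)C(C)(C)C
A3 | alternative 2 | bicyclic triisopropylsilyl dienol ether (C9=C10, C1=C2), tert-butyl ester | C1C[C@@]2(C)C(=CC1)C(O[Si](C(C)C)(C(C)C)C(C)C)=CC[C@@H]2C(=O)OC(C)(C)C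
A4 | alternative 2 | acyclic siloxyalkyne dienyne with quaternary C5 and prenyl group on C4 | C=CCCC[C@@](C)(C#CO[Si](C(C)C)(C(C)C)C(C)C)[C@H](CC=C(C)C)C(=O)OC(C)(C)C
A5 | alternative 3 | 1-silyloxy-4-vinyl-5-methyl bicyclic cross-conjugated dienone | C1=C[C@@]2(C)C(=CC1=O)[C@H](O[Si](C)(C)C(C)(C)C)CC[C@@H]2C=C
A6 | alternative 3 | 4-methylphenol with a 3-[(E)-1-silyloxy-6-(trimethylsilyl)hex-4-enyl] side chain | Cc1ccc(O)cc1[C@H](O[Si](C)(C)C(C)(C)C)CC/C=C/C[Si](C)(C)C
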